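**Numbering used throughout.** Labdane numbering is used for all decalin compounds: ring A = C1–C5 and C10; ring B = C5–C10; ring C = O, C8, C9, C11–C15; C17 is the carbon on C8, C20 the methyl on C10. Compounds are numbered 1–33 as in the steps and in the compound list.

## Analysis of the target

Compound 33 is a 3-bromolabdane: a trans-fused decalin (rings A and B) with an eight-membered cyclic ether (ring C) fused across C8–C9 and a cis-epoxide at C13–C14. It has seven stereocentres (3S,5R,8R,9R,10S,13R,14S): the equatorial 3β-bromide beside the C4 gem-dimethyl group, the ring-fusion pair C5 (α-H) and C10 (β-methyl), C9 (α-H), C8 (α ether oxygen, β axial methyl) and the two epoxide carbons. C5, C10, C9 and C8 are contiguous in ring B and include the quaternary C10 and the fully substituted C8. The epoxide oxygen lies on the face of ring C that also carries the C8 methyl, remote from any strong directing group. Sensitive groups are the trisubstituted epoxide (acid), the neopentyl secondary bromide (cannot be introduced by displacement and is at risk under reducing metals) and the tertiary ether. The hard parts are therefore the four contiguous ring B centres, an equatorial bromide next to a quaternary carbon, the medium ring and a face-selective epoxidation. The strategy rests on reading the ring B carbons C5=C6–C7=C8 as a 1-oxygenated diene and C9=C10 (with C11) as an (E)-enoate, joined through the ring A carbons C1–C4, so that one intramolecular [4+2] cycloaddition of an acyclic triene closes rings A and B together.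

## Retrosynthetic reasoning

**33 to 32.** The epoxide C–O bonds at C13 and C14 are cut last, because the epoxide is the most acid-sensitive group and the cis ring olefin of 32 is its natural precursor. The forward step must deliver oxygen to one face of a trisubstituted olefin in a flexible ring, so reagent control is planned.

**32 to 30 (through 31).** Ring C is opened at C12–C13. Cutting here, and not at O8–C15, avoids an eight-membered closure by a tertiary alkoxide. It also lets the Z geometry of C13=C14 come ready-made from a small building block, and it needs only a vinyl group on C9. The forward reaction is an intramolecular sp3–sp2 cross-coupling of a borane with a vinyl iodide.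

**30 to 26 and 29.** The O8–C15 ether bond is cut to the tertiary alcohol 26 and the allylic bromide 29. Compound 29 is traced to alcohol 28 and to alkyne 27, whose directed trans-hydrometalation fixes the Z geometry.

**26 to 23 (through 25 and 24).** The C11=C12 bond is cut to aldehyde 25, which comes from diol 24 and ester 23. The ester carbon of the cycloaddition thus becomes C11 and only C12 has to be added.

**23 to 19 (through 22, 21, 20).** The C8 carbinol is disconnected at C8–O (Markovnikov hydration of the exocyclic olefin 22) and at C8=C17 (methylenation of ketone 21). Addition of a methyl nucleophile to 21 is not used, because equatorial attack would give the C8 epimer. Ketone 21 comes from the silyl ether 19 through alcohol 20, so the C8 configuration created in the cycloaddition does not matter.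

**19 to 15 (through 18, 17, 16).** The C3–Br bond cannot be made by substitution at a neopentyl centre. It is traced to vinyl bromide 18, whose radical hydrogenation delivers hydrogen axially and leaves bromine equatorial. 18 comes from enol triflate 17, ketone 16 and alcohol 15. This block is placed before any other olefin is introduced, since the radical hydrogenation would not spare one.

**15 to 13 (through 14).** Saturation of C6=C7 and removal of the more labile C3 silyl group lead back to cycloadduct 13. C3 carries the triethylsilyl ether and C8 the tert-butyldimethylsilyl ether because C3 must be unmasked first.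

**13 to 12 (key disconnection).** C5–C10 and C8–C9 are cut, opening rings A and B at once to the acyclic triene 12. This removes two rings, two skeletal bonds and four stereocentres in one operation; the C3 silyloxy stereocentre of 12 is the only stereochemical information that has to be carried in.

**12 to 7 and 8 (through 11, 10, 9).** The silyl dienol ether is traced to the conjugated enal 11, because vinylogous enolisation of an s-trans enal gives the E enol ether. 11 comes from acetal 9 through aldehyde 10. Cutting the olefin of 9 gives aldehyde 7 and the three-carbon phosphonium salt 8.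

**7 to 2 and 4 (through 6, 5).** Aldehyde 7 comes from thioester 6, which allows reduction in the presence of the methyl enoate. The C3–C4 bond is cut by an enantioselective aldol disconnection to aldehyde 2 and ketene acetal 4; this sets the only stereocentre of the precursor and the gem-dimethyl group in one step. 2 comes from 1 by cleavage of the distal olefin, and 4 from 3.

## Alternatives that were turned down

**Alternative 1:** Ring C is disconnected at C13=C14. The diene A1 (O8 allyl ether, 3-methylbut-3-enyl chain on C9) would be closed by ring-closing metathesis with a ruthenium alkylidene (second-generation Grubbs catalyst) to the oxocene A2, which is identical with 32.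
- For: the ring enforces the cis olefin, the catalyst tolerates the bromide and the ether, and the O-alkylating agent is simpler than 29. As a ring C closure it is probably at least as dependable as the borane coupling used here.
- Against: it forms one bond, one ring and no stereocentre, and leaves the decalin with its contiguous centres unsolved. A1 needs a four-carbon chain on C9 (two extra C–C bond formations from the C11 ester), and the 1,1-disubstituted olefin makes the medium-ring metathesis slow.
- Comparison: the chosen route accepts a less proven ring closure, but needs only a one-carbon extension at C9 and spends its key step on rings A and B and the centres C5, C9 and C10.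

**Alternative 2:** Ring A is disconnected at C1–C10 and C4–C5. The ring B ketone A3 would be annulated with pent-1-en-3-one A4 under hydroxide in an alcohol (Robinson annulation) to the enone A5.
- For: cheap, classical, forms the quaternary C10 and delivers C3 as a ketone and C8 fully substituted. On these two points it is stronger than the chosen route, which needs an oxidation at C3 and a four-step adjustment at C8.
- Against: A3 already contains the C8 and C9 centres and needs its own enantioselective synthesis. The annulation sets only C10, by an untested facial preference. A5 still lacks the second C4 methyl and the trans ring fusion (a reductive alkylation). The C9 vinyl group of A5 would not survive the radical hydrogenation that installs the bromide.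
- Comparison: one ring and one stereocentre per key step, against two rings and four centres from a precursor made in eight steps.

**Alternative 3:** The side chain is disconnected at C12–C13 and C14–C15. The organocopper reagent from iodide A6 would add syn across propyne A7, and the resulting alkenylcopper would be trapped with carbon dioxide A8 to give the (Z)-acid A9.
- For: a one-flask, geometry-defined assembly of the Z trisubstituted olefin from very simple reagents. In olefin control it equals the chosen route, which obtains the same geometry from 28.
- Against: no ring and no stereocentre is formed. The organometallic must be generated from a primary iodide next to a secondary bromide. Ring C must then be closed at O8–C15 by a tertiary alkoxide, after reduction and activation of the acid, with six-membered SN2′ closure as a competitor. A6 itself requires a two-carbon chain on C9.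
- Comparison: it solves a side-chain problem that the chosen route handles with a separately made four-carbon reagent, and leaves the core untouched.

Key step: step 9

**Remarks.**
- In 2–12 the chain atoms C1–C11 of the ester correspond to labdane C11, C9, C10, C1, C2, C3, C4, C5, C6, C7, C8.
- The D-valine-derived promoter in step 3 is assumed to give the 6S carbinol; if the sense were opposite, its enantiomer would be used.

## Route

Step 1
Reactants: 1 methyl geranate, methyl (2E)-3,7-dimethylocta-2,6-dienoate
Product: 2 methyl (2E)-3-methyl-6-oxohex-2-enoate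
Conditions: O3 (1.0 equiv), CH2Cl2, −78 °C; Me2S, −78 °C → rt
Reagents that add atoms: ozone, [O-][O+]=O
Why: Ozonolysis with reductive work-up; the electron-rich trisubstituted distal olefin reacts much faster with electrophilic ozone than the ester-conjugated olefin, so one equivalent should cleave only the former.

Step 2
Reactants: 3 S-ethyl 2-methylpropanethioate
Product: 4 {[1-(ethylsulfanyl)-2-methylprop-1-en-1-yl]oxy}trimethylsilane
Conditions: LiN(i-Pr)2, THF, −78 °C; Me3SiCl, −78 °C → rt
Reagents that add atoms: chlorotrimethylsilane, C[Si](C)(C)Cl
Why: O-silylation of the lithium thioester enolate; the ketene acetal is symmetric at the nucleophilic carbon, so no enolate geometry has to be controlled.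

Step 3
Reactants: 2 methyl (2E)-3-methyl-6-oxohex-2-enoate; 4 silyl ketene thioacetal
Product: 5 methyl (2E,6S)-8-(ethylsulfanyl)-6-hydroxy-3,7,7-trimethyl-8-oxooct-2-enoate
Conditions: N-tosyl-D-valine, BH3·THF, CH2Cl2, 0 °C → rt; then 2 and 4, −78 °C; pH 7 buffer
Reagents that add atoms: none
Why: Enantioselective Mukaiyama aldol addition promoted by a valine-derived oxazaborolidinone, which binds the aldehyde and shields one face; this sets the carbinol centre (later C3) as 6S and builds the gem-dimethyl carbon in the same bond formation.

Step 4
Reactants: 5 β-hydroxy thioester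
Product: 6 methyl (2E,6S)-8-(ethylsulfanyl)-3,7,7-trimethyl-8-oxo-6-[(triethylsilyl)oxy]oct-2-enoate
Conditions: Et3SiOTf, 2,6-lutidine, CH2Cl2, −78 → 0 °C
Reagents that add atoms: triethylsilyl trifluoromethanesulfonate, CC[Si](CC)(CC)OS(=O)(=O)C(F)(F)F
Why: Silyl triflate silylation of a hindered secondary alcohol under non-nucleophilic base; no retro-aldol pathway is opened because no alkoxide is formed.

Step 5
Reactants: 6 silyl-protected thioester
Product: 7 methyl (2E,6S)-3,7,7-trimethyl-8-oxo-6-[(triethylsilyl)oxy]oct-2-enoate
Conditions: Et3SiH, 10% Pd/C, acetone, rt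
Reagents that add atoms: none
Why: Fukuyama reduction; palladium inserts into the C–S bond and the acylpalladium is reduced by the silane to the aldehyde, leaving the methyl enoate and the silyl ether untouched and stopping at the aldehyde stage.

Step 6
Reactants: 7 aldehyde; 8 [2-(1,3-dioxolan-2-yl)ethyl]triphenylphosphonium bromide
Product: 9 methyl (2E,6S,8Z)-10-(1,3-dioxolan-2-yl)-3,7,7-trimethyl-6-[(triethylsilyl)oxy]deca-2,8-dienoate
Conditions: 8, KN(SiMe3)2, THF, 0 °C; then 7, −78 °C → rt
Reagents that add atoms: none
Why: Wittig olefination with a non-stabilised ylide on a non-enolisable aldehyde; the Z geometry expected here is of no consequence because this double bond is moved in the next step.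

Step 7
Reactants: 9 acetal
Product: 11 methyl (2E,6S,9E)-3,7,7-trimethyl-11-oxo-6-[(triethylsilyl)oxy]undeca-2,9-dienoate, via (Z)-β,γ-unsaturated aldehyde 10 (not isolated)
Conditions: Et3SiOTf, 2,4,6-collidine, CH2Cl2, 0 °C; H2O; then DBU (cat.), CH2Cl2, rt
Reagents that add atoms: water, O
Why: Acetal cleavage through a collidinium intermediate under non-acidic conditions keeps the triethylsilyl ether; base-catalysed prototropic shift through the dienolate then moves the olefin into conjugation and gives the thermodynamically favoured (E)-enal.

Step 8
Reactants: 11 (E)-enal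
Product: 12 methyl (2E,6S,8E,10E)-11-[(tert-butyldimethylsilyl)oxy]-3,7,7-trimethyl-6-[(triethylsilyl)oxy]undeca-2,8,10-trienoate
Conditions: t-BuMe2SiOTf, Et3N, CH2Cl2, −20 → 0 °C
Reagents that add atoms: tert-butyldimethylsilyl trifluoromethanesulfonate, CC(C)(C)[Si](C)(C)OS(=O)(=O)C(F)(F)F
Why: Vinylogous silyl enol ether formation: O-silylation of the s-trans enal followed by γ-deprotonation gives the E enol ether, and the new C5=C6 bond should be E because the Z isomer would press the quaternary C4 against C7–H; the far less reactive ester is not enolised.

Step 9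
Reactants: 12 acyclic silyloxy triene ester
Product: 13 cycloadduct: trans-decalin methyl ester with 3β-OSiEt3, 8β-OSiMe2t-Bu, 9β-CO2Me, 10β-CH3, 5α-H and a C6=C7 double bond
Conditions: toluene (5 mM), BHT (cat.), 180 °C, sealed base-washed tube
Reagents that add atoms: none
Why: Thermal type 1 intramolecular Diels–Alder reaction, a concerted asynchronous [4+2] between the electron-rich 1-silyloxy diene (C5=C6–C7=C8) and the enoate (C9=C10); the closest known reaction type is the thermal cyclisation of 1,7,9-decatrienes carrying a terminal ester on the dienophile to give decalins. Ring B is closed as the cyclohexene of the cycloaddition itself (both new bonds, C5–C10 and C8–C9, lie in it), and ring A is closed by the C5–C10 bond through the four-carbon tether C1–C4, which folds as a chair. Regiochemistry is fixed by the tether and is electronically matched, since the diene terminus remote from oxygen (C5) meets the β-carbon of the enoate (C10). C9 relative to C10 follows from suprafacial addition to the E enoate, which leaves the C10 methyl and the ester cis. The C5/C10 ring fusion is trans only through the ester-endo, tether-exo transition state; this is the selectivity the step needs, and it is supported by secondary overlap of the ester with the diene and by the chair tether but is not guaranteed. C8 is set β (cis to the ester) by the E enol ether in the endo mode, which is immaterial because C8 is later oxidised. The absolute sense comes from the C3 triethylsilyloxy group, which takes the equatorial position of the chair tether so that the diene reaches one face of the enoate only.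

Step 10
Reactants: 13 cycloadduct
Product: 15 3β-hydroxy ester (8β-OSiMe2t-Bu, 9β-CO2Me, ring B saturated), via saturated bis-silyl ether 14 (not isolated)
Conditions: H2 (1 atm), 10% Pd/C, EtOAc, rt; filter; PPTS, MeOH, rt
Reagents that add atoms: none
Why: Heterogeneous hydrogenation of the only olefin creates no stereocentre; mild acid methanolysis then removes the triethylsilyl ether, which is far more labile than the secondary tert-butyldimethylsilyl ether.

Step 11
Reactants: 15 3β-alcohol
Product: 16 3-ketone (8β-OSiMe2t-Bu, 9β-CO2Me)
Conditions: Dess–Martin periodinane, NaHCO3, CH2Cl2, rt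
Reagents that add atoms: none
Why: Dess–Martin oxidation of a hindered secondary alcohol under buffered, neutral conditions that leave the silyl ether and the ester untouched.

Step 12
Reactants: 16 3-ketone
Product: 17 3-(trifluoromethanesulfonyloxy)-2-ene (enol triflate; 8β-OSiMe2t-Bu, 9β-CO2Me)
Conditions: KN(SiMe3)2, THF, −78 °C; PhNTf2, −78 → 0 °C
Reagents that add atoms: N-phenylbis(trifluoromethanesulfonimide), O=S(=O)(N(c1ccccc1)S(=O)(=O)C(F)(F)F)C(F)(F)F
Why: Kinetic enolate formation and O-triflation; C4 is quaternary, so only the C2 enolate can form, and the ketone is deprotonated much faster than the hindered ester α-position.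

Step 13
Reactants: 17 enol triflate
Product: 18 3-bromo-2-ene (vinyl bromide; 8β-OSiMe2t-Bu, 9β-CO2Me)
Conditions: Ni(cod)2 (10 mol %), LiBr, DMA/THF (1:3), rt
Reagents that add atoms: lithium bromide, [Li+].[Br-]
Why: Nickel-catalysed halogenation of an enol triflate: oxidative addition of zerovalent nickel into the C–O bond, triflate–bromide exchange and reductive elimination, under neutral conditions that avoid any cation at C3 and hence any methyl shift from C4.

Step 14
Reactants: 18 vinyl bromide
Product: 19 3β-bromide (8β-OSiMe2t-Bu, 9β-CO2Me)
Conditions: Mn(dpm)3 (10 mol %), PhSiH3, t-BuOOH, i-PrOH, rt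
Reagents that add atoms: none
Why: Hydrogen-atom-transfer hydrogenation: the manganese hydride gives H to C2 and leaves the bromine-stabilised radical at C3, which takes the second hydrogen along the axial α trajectory, so bromine ends equatorial (3β, the thermodynamic isomer); no metal surface is present to cleave the C–Br bond.

Step 15
Reactants: 19 3β-bromo silyl ether
Product: 20 3β-bromo-8β-hydroxy ester
Conditions: HF·pyridine, THF, 0 °C → rt
Reagents that add atoms: none
Why: Fluoride-driven cleavage of the axial silyl ether under weakly acidic conditions, which avoids base-induced retro-aldol of the β-hydroxy ester and does not touch the bromide.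

Step 16
Reactants: 20 8β-alcohol
Product: 21 3β-bromo-8-oxo ester (β-keto ester, 9β-CO2Me)
Conditions: Dess–Martin periodinane, NaHCO3, CH2Cl2, rt
Reagents that add atoms: none
Why: Dess–Martin oxidation removes the C8 stereocentre; the enolisable C9 keeps its ester equatorial (β), which is the thermodynamic arrangement.

Step 17
Reactants: 21 β-keto ester
Product: 22 3β-bromo-8(17)-ene ester (exocyclic methylene at C8, 9β-CO2Me)
Conditions: Zn, CH2Br2, TiCl4, THF, 0 °C; then 21, CH2Cl2, rt
Reagents that add atoms: dibromomethane, BrCBr
Why: Lombardo methylenation; the weakly basic zinc–titanium methylene reagent adds to the ketone carbonyl of readily enolised substrates where a phosphorus ylide would act as a base, and it does not attack the ester.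

Step 18
Reactants: 22 exocyclic olefin
Product: 23 3β-bromo-8α-hydroxy-8β-methyl ester (9β-CO2Me)
Conditions: Co(acac)2 (20 mol %), PhSiH3, O2 (1 atm), THF, rt
Reagents that add atoms: dioxygen, O=O
Why: Mukaiyama hydration: hydrogen-atom transfer to C17 gives the tertiary C8 radical, which is trapped by oxygen on the α face because the β (axial) trajectory is blocked by the syn-axial C10 methyl; this places the oxygen α and equatorial and the new methyl β and axial.

Step 19
Reactants: 23 hydroxy ester
Product: 24 3β-bromo-8α,11-diol
Conditions: i-Bu2AlH (4 equiv), CH2Cl2, −78 → 0 °C; aq. KNaC4H4O6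
Reagents that add atoms: none
Why: Hydride reduction of the ester to the primary alcohol; the aluminium hydride does not displace the hindered equatorial neopentyl bromide at low temperature.

Step 20
Reactants: 24 diol
Product: 25 3β-bromo-8α-hydroxy-11-aldehyde
Conditions: Dess–Martin periodinane, NaHCO3, CH2Cl2, 0 °C
Reagents that add atoms: none
Why: Dess–Martin oxidation affects only the primary alcohol since the tertiary one has no carbinol hydrogen; buffered neutral conditions limit dehydration, and the formyl group at C9 stays equatorial.

Step 21
Reactants: 25 hydroxy aldehyde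
Product: 26 3β-bromo-8α-hydroxy-9β-vinyl decalin (C11=C12)
Conditions: Ph3PCH3Br, KN(SiMe3)2 (slightly less than the salt), THF, 0 °C; then 25, −78 → 0 °C
Reagents that add atoms: methyltriphenylphosphonium bromide, C[P+](c1ccccc1)(c1ccccc1)c1ccccc1.[Br-]
Why: Wittig methylenation; the ylide is a weaker base than a tertiary alkoxide, so the 8-hydroxyl stays protonated and retro-aldol cleavage is not triggered, while addition to the aldehyde is fast at low temperature.

Step 22
Reactants: 27 but-2-yn-1-ol
Product: 28 (2Z)-3-iodobut-2-en-1-ol
Conditions: NaAlH2(OCH2CH2OMe)2, Et2O, 0 °C → rt; I2, THF, −78 °C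
Reagents that add atoms: iodine, II
Why: Alkoxide-directed trans-hydroalumination places aluminium on C3 cis to the carbinol carbon through a five-membered alanate; iodinolysis with retention gives the Z vinyl iodide.

Step 23
Reactants: 28 (2Z)-3-iodobut-2-en-1-ol
Product: 29 (2Z)-1-bromo-3-iodobut-2-ene
Conditions: CBr4, PPh3, CH2Cl2, 0 °C
Reagents that add atoms: tetrabromomethane, BrC(Br)(Br)Br
Why: Appel bromination of a primary allylic alcohol under neutral conditions that do not isomerise the vinyl iodide.

Step 24
Reactants: 26 tertiary alcohol; 29 allylic bromide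
Product: 30 O8-[(2Z)-3-iodobut-2-enyl] ether of 26
Conditions: NaH, THF/DMF, Bu4NI (cat.), 0 °C → rt
Reagents that add atoms: none
Why: Williamson etherification of a tertiary alkoxide with a reactive primary allylic halide; the equatorial neopentyl bromide has no antiperiplanar hydrogen and is inert to substitution, and with the vinyl group already in place there is no carbonyl for a retro-aldol.

Step 25
Reactants: 30 vinyl iodide ether
Product: 32 oxocene: 3β-bromo tricycle with the cis C13=C14 olefin in ring C, via alkyl-9-BBN borane 31 (not isolated)
Conditions: 9-BBN, THF, rt → 40 °C; then slow addition to Pd(dppf)Cl2 (15 mol %), AsPh3, Cs2CO3, DMF/THF/H2O, 50 °C (2 mM)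
Reagents that add atoms: none
Why: Intramolecular B-alkyl Suzuki–Miyaura coupling: anti-Markovnikov hydroboration of the vinyl group puts boron on C12, zerovalent palladium inserts into the C13–I bond with retention of the Z geometry, and base-assisted transmetalation and reductive elimination form C12–C13; the two tether ends are equatorial and gauche on ring B, which favours closure.

Step 26
Reactants: 32 oxocene
Product: 33 target, (3S,5R,8R,9R,10S,13R,14S)-3-bromo-8,15:13,14-diepoxylabdane
Conditions: enantiomer of the fructose-derived Shi ketone (L-series, 30 mol %), KHSO5, K2CO3, Bu4NHSO4, MeCN/dimethoxymethane/aq. Na2B4O7 buffer, 0 °C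
Reagents that add atoms: potassium peroxymonosulfate, [K+].[O-]S(=O)(=O)OO
Why: Shi epoxidation: the chiral dioxirane transfers oxygen in a concerted spiro transition state, so the cis ring geometry is retained; by the model established for 1-substituted cycloalkenes, the L-series ketone should deliver oxygen to the face giving 13R,14S, independent of the conformational bias of ring C.

## Compound list

1 | methyl geranate, methyl (2E)-3,7-dimethylocta-2,6-dienoate | CC(C)=CCC/C(C)=C/C(=O)OC | starting material
2 | methyl (2E)-3-methyl-6-oxohex-2-enoate | O=CCC/C(C)=C/C(=O)OC | intermediate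
3 | S-ethyl 2-methylpropanethioate | CCSC(=O)C(C)C | starting material
4 | {[1-(ethylsulfanyl)-2-methylprop-1-en-1-yl]oxy}trimethylsilane | CC(C)=C(SCC)O[Si](C)(C)C | intermediate
5 | methyl (2E,6S)-8-(ethylsulfanyl)-6-hydroxy-3,7,7-trimethyl-8-oxooct-2-enoate | CCSC(=O)C(C)(C)[C@@H](O)CC/C(C)=C/C(=O)OC | intermediate
6 | methyl (2E,6S)-8-(ethylsulfanyl)-3,7,7-trimethyl-8-oxo-6-[(triethylsilyl)oxy]oct-2-enoate | CCSC(=O)C(C)(C)[C@@H](O[Si](CC)(CC)CC)CC/C(C)=C/C(=O)OC | intermediate
7 | methyl (2E,6S)-3,7,7-trimethyl-8-oxo-6-[(triethylsilyl)oxy]oct-2-enoate | O=CC(C)(C)[C@@H](O[Si](CC)(CC)CC)CC/C(C)=C/C(=O)OC | intermediate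
8 | [2-(1,3-dioxolan-2-yl)ethyl]triphenylphosphonium bromide | [Br-].C1COC(CC[P+](c2ccccc2)(c2ccccc2)c2ccccc2)O1 | starting material
9 | methyl (2E,6S,8Z)-10-(1,3-dioxolan-2-yl)-3,7,7-trimethyl-6-[(triethylsilyl)oxy]deca-2,8-dienoate | C1COC(C/C=C\C(C)(C)[C@@H](O[Si](CC)(CC)CC)CC/C(C)=C/C(=O)OC)O1 | intermediate
10 | methyl (2E,6S,8Z)-3,7,7-trimethyl-11-oxo-6-[(triethylsilyl)oxy]undeca-2,8-dienoate | O=CC/C=C\C(C)(C)[C@@H](O[Si](CC)(CC)CC)CC/C(C)=C/C(=O)OC | intermediate
11 | methyl (2E,6S,9E)-3,7,7-trimethyl-11-oxo-6-[(triethylsilyl)oxy]undeca-2,9-dienoate | O=C/C=C/CC(C)(C)[C@@H](O[Si](CC)(CC)CC)CC/C(C)=C/C(=O)OC | intermediate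
12 | methyl (2E,6S,8E,10E)-11-[(tert-butyldimethylsilyl)oxy]-3,7,7-trimethyl-6-[(triethylsilyl)oxy]undeca-2,8,10-trienoate | CC(C)(C)[Si](C)(C)O/C=C/C=C/C(C)(C)[C@@H](O[Si](CC)(CC)CC)CC/C(C)=C/C(=O)OC | intermediate
13 | cycloadduct: trans-decalin, 3β-OSiEt3, 8β-OSiMe2t-Bu, 9β-CO2Me, 10β-CH3, 5α-H, C6=C7 | CC1(C)[C@@H](O[Si](CC)(CC)CC)CC[C@]2(C)[C@@H](C(=O)OC)[C@@H](O[Si](C)(C)C(C)(C)C)C=C[C@@H]12 | intermediate
14 | saturated bis-silyl ether (13 with C6–C7 saturated) | CC1(C)[C@@H](O[Si](CC)(CC)CC)CC[C@]2(C)[C@@H](C(=O)OC)[C@@H](O[Si](C)(C)C(C)(C)C)CC[C@@H]12 | intermediate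
15 | 3β-hydroxy-8β-OSiMe2t-Bu-9β-CO2Me decalin | CC1(C)[C@@H](O)CC[C@]2(C)[C@@H](C(=O)OC)[C@@H](O[Si](C)(C)C(C)(C)C)CC[C@@H]12 | intermediate
16 | 3-oxo-8β-OSiMe2t-Bu-9β-CO2Me decalin | CC1(C)C(=O)CC[C@]2(C)[C@@H](C(=O)OC)[C@@H](O[Si](C)(C)C(C)(C)C)CC[C@@H]12 | intermediate
17 | 3-triflyloxy-2-ene (enol triflate) | CC1(C)C(OS(=O)(=O)C(F)(F)F)=CC[C@]2(C)[C@@H](C(=O)OC)[C@@H](O[Si](C)(C)C(C)(C)C)CC[C@@H]12 | intermediate
18 | 3-bromo-2-ene (vinyl bromide) | CC1(C)C(Br)=CC[C@]2(C)[C@@H](C(=O)OC)[C@@H](O[Si](C)(C)C(C)(C)C)CC[C@@H]12 | intermediate
19 | 3β-bromo-8β-OSiMe2t-Bu-9β-CO2Me decalin | CC1(C)[C@@H](Br)CC[C@]2(C)[C@@H](C(=O)OC)[C@@H](O[Si](C)(C)C(C)(C)C)CC[C@@H]12 | intermediate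
20 | 3β-bromo-8β-hydroxy-9β-CO2Me decalin | CC1(C)[C@@H](Br)CC[C@]2(C)[C@@H](C(=O)OC)[C@@H](O)CC[C@@H]12 | intermediate
21 | 3β-bromo-8-oxo-9β-CO2Me decalin (β-keto ester) | CC1(C)[C@@H](Br)CC[C@]2(C)[C@@H](C(=O)OC)C(=O)CC[C@@H]12 | intermediate
22 | 3β-bromo-8(17)-ene-9β-CO2Me decalin | CC1(C)[C@@H](Br)CC[C@]2(C)[C@@H](C(=O)OC)C(=C)CC[C@@H]12 | intermediate
23 | 3β-bromo-8α-hydroxy-8β-methyl-9β-CO2Me decalin | CC1(C)[C@@H](Br)CC[C@]2(C)[C@@H](C(=O)OC)[C@](C)(O)CC[C@@H]12 | intermediate
24 | 3β-bromo-8α,11-diol | CC1(C)[C@@H](Br)CC[C@]2(C)[C@@H](CO)[C@](C)(O)CC[C@@H]12 | intermediate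
25 | 3β-bromo-8α-hydroxy-11-aldehyde | CC1(C)[C@@H](Br)CC[C@]2(C)[C@@H](C=O)[C@](C)(O)CC[C@@H]12 | intermediate
26 | 3β-bromo-8α-hydroxy-9β-vinyl decalin | CC1(C)[C@@H](Br)CC[C@]2(C)[C@@H](C=C)[C@](C)(O)CC[C@@H]12 | intermediate
27 | but-2-yn-1-ol | CC#CCO | starting material
28 | (2Z)-3-iodobut-2-en-1-ol | C/C(I)=C/CO | intermediate
29 | (2Z)-1-bromo-3-iodobut-2-ene | C/C(I)=C/CBr | intermediate
30 | 3β-bromo-9β-vinyl-8α-[(2Z)-3-iodobut-2-enyloxy] decalin | CC1(C)[C@@H](Br)CC[C@]2(C)[C@@H](C=C)[C@](C)(OC/C=C(/C)I)CC[C@@H]12 | intermediate
31 | alkyl-9-BBN borane (30 with C9–CH2CH2–B(9-BBN)) | CC1(C)[C@@H](Br)CC[C@]2(C)[C@@H](CCB3C4CCCC3CCC4)[C@](C)(OC/C=C(/C)I)CC[C@@H]12 | intermediate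
32 | 3β-bromo oxocene (cis C13=C14 in ring C) | CC1(C)[C@@H](Br)CC[C@]2(C)[C@H]3CC/C(C)=C\CO[C@]3(C)CC[C@@H]12 | intermediate
33 | (3S,5R,8R,9R,10S,13R,14S)-3-bromo-8,15:13,14-diepoxylabdane (CNP0311742.2) | CC1(C)[C@@H](Br)CC[C@]2(C)[C@H]3CC[C@@]4(C)O[C@H]4CO[C@]3(C)CC[C@@H]12 | target

## Step count and least certain steps

Total step count: 26. Longest linear sequence: 23 (steps 1, 3–21, 24–26).

**Step 9 (key step).** What may go wrong: too little preference for the ester-endo transition state, so that the trans ring fusion is eroded; the exo mode avoids the contact between the C10 methyl and the axial C4 methyl. The trisubstituted enoate may also cyclise so slowly that the dienol ether decomposes. The fallback sets out from 12 and returns at 13. The ester of 12 is reduced with i-Bu2AlH to (2E,6S,8E,10E)-11-[(tert-butyldimethylsilyl)oxy]-3,7,7-trimethyl-6-[(triethylsilyl)oxy]undeca-2,8,10-trien-1-ol F1 and oxidised with MnO2 to the corresponding trienal F2. The formyl group is a stronger acceptor with a more pronounced endo preference, so F2 should cyclise at lower temperature to the 9β-formyl cycloadduct F3. Pinnick oxidation (NaClO2, NaH2PO4, 2-methylbut-2-ene) gives the 9β-carboxylic acid F4, and methylation with trimethylsilyldiazomethane gives 13.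

**Step 25.** What may go wrong: closure of the eight-membered ring may be slower than protodeboronation, β-hydride elimination from the alkylpalladium intermediate or intermolecular coupling. The fallback sets out from 26 and returns at 32. 26 is hydroborated with excess 9-BBN to the 8α-hydroxy C12 borane F5, which is coupled intermolecularly under the same palladium conditions with 28 to give the 8α-hydroxy (13Z)-15-alcohol F6. The primary allylic hydroxyl is converted into the (13Z)-15-chloride F7 (MsCl, Et3N, LiCl), and NaH under high dilution closes ring C by O8–C15 Williamson etherification to 32. Six-membered SN2′ closure is the competitor to watch.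

**Step 26.** What may go wrong: poor facial selectivity if the conformation of ring C exposes the face opposite to the one the chiral oxidant prefers. The fallback sets out from 32 and returns at 33. N-bromosuccinimide in aqueous THF gives the 13-hydroxy-14-bromide (bromohydrin) F8 by anti opening of the bromonium ion formed on the accessible face; K2CO3 in MeOH then closes the epoxide on the opposite face. This is the remedy if electrophiles prefer the wrong face of the olefin.

**Step 14.** What may go wrong: loss of bromine, by hydrogen-atom transfer to C3 followed by β-scission or by reduction of the C–Br bond, and incomplete axial hydrogen delivery. The fallback sets out from 18 and returns at 19: syn hydrogenation over Rh/Al2O3 with H2, which adds both hydrogens from the open α face and therefore also leaves bromine β. It makes no new compound (entry F0).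

**Step 18.** What may go wrong: poor facial selectivity in the oxygen capture of the C8 radical, and plain reduction of the olefin. The fallback sets out from 22 and returns at 24, bypassing 23. Peracid epoxidation (m-chloroperbenzoic acid) from the α face gives the 8α,17-epoxide F9; LiAlH4 at 0 °C opens it at C17 and reduces the ester in the same operation.

**Step 17.** What may go wrong: enolisation of the β-keto ester by the organometallic reagent in place of carbonyl addition. The fallback sets out from 21 and returns at 22. Peterson olefination: Me3SiCH2Li with CeCl3 adds to the ketone to give the 8-hydroxy-8-(trimethylsilylmethyl) ester F10, and HF·pyridine eliminates it to 22.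

## Further compounds

F1 | step 9 | (2E,6S,8E,10E)-11-[(tert-butyldimethylsilyl)oxy]-3,7,7-trimethyl-6-[(triethylsilyl)oxy]undeca-2,8,10-trien-1-ol | CC(C)(C)[Si](C)(C)O/C=C/C=C/C(C)(C)[C@@H](O[Si](CC)(CC)CC)CC/C(C)=C/CO
F2 | step 9 | (2E,6S,8E,10E)-11-[(tert-butyldimethylsilyl)oxy]-3,7,7-trimethyl-6-[(triethylsilyl)oxy]undeca-2,8,10-trienal | CC(C)(C)[Si](C)(C)O/C=C/C=C/C(C)(C)[C@@H](O[Si](CC)(CC)CC)CC/C(C)=C/C=O
F3 | step 9 | 9β-formyl cycloadduct (13 with CHO in place of CO2Me) | CC1(C)[C@@H](O[Si](CC)(CC)CC)CC[C@]2(C)[C@@H](C=O)[C@@H](O[Si](C)(C)C(C)(C)C)C=C[C@@H]12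
F4 | step 9 | 9β-carboxylic acid cycloadduct | CC1(C)[C@@H](O[Si](CC)(CC)CC)CC[C@]2(C)[C@@H](C(=O)O)[C@@H](O[Si](C)(C)C(C)(C)C)C=C[C@@H]12
F5 | step 25 | 8α-hydroxy C12 alkyl-9-BBN borane from 26 | CC1(C)[C@@H](Br)CC[C@]2(C)[C@@H](CCB3C4CCCC3CCC4)[C@](C)(O)CC[C@@H]12
F6 | step 25 | 3β-bromo-8α-hydroxy (13Z)-15-alcohol | CC1(C)[C@@H](Br)CC[C@]2(C)[C@@H](CC/C(C)=C\CO)[C@](C)(O)CC[C@@H]12
F7 | step 25 | 3β-bromo-8α-hydroxy (13Z)-15-chloride | CC1(C)[C@@H](Br)CC[C@]2(C)[C@@H](CC/C(C)=C\CCl)[C@](C)(O)CC[C@@H]12
F8 | step 26 | 13-hydroxy-14-bromide (bromohydrin) of 32 | CC1(C)[C@@H](Br)CC[C@]2(C)[C@H]3CC[C@@](C)(O)[C@H](Br)CO[C@]3(C)CC[C@@H]12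
F0 | step 14 | none | none
F9 | step 18 | 3β-bromo-8α,17-epoxide ester | CC1(C)[C@@H](Br)CC[C@]2(C)[C@@H](C(=O)OC)[C@@]3(CO3)CC[C@@H]12
F10 | step 17 | 3β-bromo-8-hydroxy-8-(trimethylsilylmethyl) ester | CC1(C)[C@@H](Br)CC[C@]2(C)[C@@H](C(=O)OC)[C@@](C[Si](C)(C)C)(O)CC[C@@H]12
A1 | alternative 1 | metathesis substrate: 3β-bromo-8α-allyloxy-9β-(3-methylbut-3-enyl) decalin | CC1(C)[C@@H](Br)CC[C@]2(C)[C@@H](CCC(C)=C)[C@](C)(OCC=C)CC[C@@H]12
A2 | alternative 1 | 3β-bromo oxocene (cis C13=C14) | CC1(C)[C@@H](Br)CC[C@]2(C)[C@H]3CC/C(C)=C\CO[C@]3(C)CC[C@@H]12
A3 | alternative 2 | ring B ketone: 2-methylcyclohexanone with C8 methyl and triethylsilyl ether and C9 vinyl group | O=C1CC[C@@](C)(O[Si](CC)(CC)CC)[C@H](C=C)C1C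
A4 | alternative 2 | pent-1-en-3-one | C=CC(=O)CC
A5 | alternative 2 | bicyclic 4-methyl enone | CC1=C2CC[C@@](C)(O[Si](CC)(CC)CC)[C@H](C=C)[C@@]2(C)CCC1=O
A6 | alternative 3 | C12 iodide on the 3β-bromodecalin with C8 triethylsilyl ether | CC1(C)[C@@H](Br)CC[C@]2(C)[C@@H](CCI)[C@](C)(O[Si](CC)(CC)CC)CC[C@@H]12
A7 | alternative 3 | propyne | CC#C
A8 | alternative 3 | carbon dioxide | O=C=O
A9 | alternative 3 | (Z)-3-methylalk-2-enoic acid side chain on the bromodecalin | CC1(C)[C@@H](Br)CC[C@]2(C)[C@@H](CC/C(C)=C\C(=O)O)[C@](C)(O[Si](CC)(CC)CC)CC[C@@H]12
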